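**Strategy.** The target is a pseudo-meso syn-1,3-diacetate: C3 and C5 differ only through the extra methoxy group on the C7 aryl ring, so no catalyst can tell the two carbinols apart once both arms are in place. The route therefore carries both oxygens as C–B bonds and forms C3–C4 by lithiation–borylation: a sparteine-derived α-lithiated benzoate (C1–C3, guaiacyl arm) is inserted into the primary C–B bond of an enantioenriched 1,2-bis(boronic ester) (C4–C7, syringyl arm). One operation joins the two different arms, sets C3 under reagent control next to C5 from alkene diboration, and delivers the syn-1,3-diol after oxidation.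

Key step: step 7

Remark on numbering: C1 of the heptane chain bears the 4-hydroxy-3-methoxyphenyl ring and C7 the 4-hydroxy-3,5-dimethoxyphenyl ring; the target is (3R,5S), i.e. syn.

Assumption: in step 6 the (R,R)-TADDOL-derived phosphonite is taken to give the (R)-configured bis(boronate) 10 (the one that would oxidise to the (S)-1,2-diol). If a trial shows the opposite sense, the (S,S)-ligand is used and nothing else changes.

**Step 1**
Reactants: 1 eugenol (4-allyl-2-methoxyphenol)
Product: 2 (4-allyl-2-methoxyphenoxy)triisopropylsilane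
Conditions: TIPSCl (1.2 equiv), imidazole (2.5 equiv), DMF, rt
Reagents that add atoms: chlorotriisopropylsilane, CC(C)[Si](Cl)(C(C)C)C(C)C
Why: Imidazole-promoted O-silylation of the phenol should give a TIPS ether that has no acidic C–H for s-BuLi, resists Grignard and perborate conditions, and is cleaved last by fluoride.

**Step 2**
Reactants: 2 (4-allyl-2-methoxyphenoxy)triisopropylsilane
Product: 4 3-[3-methoxy-4-(triisopropylsilyloxy)phenyl]propan-1-ol, via B-alkyl-9-BBN adduct 3 (not isolated)
Conditions: 9-BBN (0.5 M in THF, 1.2 equiv), THF, 0 °C to rt; then NaBO3·4H2O, H2O, rt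
Reagents that add atoms: sodium perborate tetrahydrate, [Na+].[O-]B1OO1.O.O.O.O
Why: Anti-Markovnikov hydroboration of the terminal alkene with the bulky borane and mild perborate oxidation of the C–B bond (hydroboration–oxidation) should give the primary alcohol without touching the aryl silyl ether.

**Step 3**
Reactants: 4 3-[3-methoxy-4-(triisopropylsilyloxy)phenyl]propan-1-ol
Product: 5 3-[3-methoxy-4-(triisopropylsilyloxy)phenyl]propyl 2,4,6-triisopropylbenzoate
Conditions: 2,4,6-triisopropylbenzoic acid (1.2 equiv), PPh3, DIAD, THF, 0 °C to rt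
Reagents that add atoms: 2,4,6-triisopropylbenzoic acid, CC(C)c1cc(C(C)C)c(C(=O)O)c(C(C)C)c1
Why: Mitsunobu esterification of the primary alcohol should install the hindered benzoate, whose shielded carbonyl resists s-BuLi and later serves as directing and leaving group.

**Step 4**
Reactants: 6 4-bromo-2,6-dimethoxyphenol
Product: 7 (4-bromo-2,6-dimethoxyphenoxy)triisopropylsilane
Conditions: TIPSOTf (1.2 equiv), 2,6-lutidine (2 equiv), CH2Cl2, 0 °C to rt
Reagents that add atoms: triisopropylsilyl trifluoromethanesulfonate, CC(C)[Si](OS(=O)(=O)C(F)(F)F)(C(C)C)C(C)C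
Why: The silyl triflate is reactive enough to silylate the doubly ortho-substituted phenol (O-silylation).

**Step 5**
Reactants: 7 (4-bromo-2,6-dimethoxyphenoxy)triisopropylsilane; 8 but-3-en-1-ylmagnesium bromide
Product: 9 [4-(but-3-en-1-yl)-2,6-dimethoxyphenoxy]triisopropylsilane
Conditions: Pd(dppf)Cl2·CH2Cl2 (3 mol %), THF, 0 °C to 50 °C
Reagents that add atoms: but-3-en-1-ylmagnesium bromide (8), C=CCC[Mg]Br
Why: Kumada–Corriu sp2–sp3 coupling; the wide-bite-angle dppf ligand should favour reductive elimination over β-hydride elimination, so the terminal alkene stays in place.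

**Step 6**
Reactants: 9 [4-(but-3-en-1-yl)-2,6-dimethoxyphenoxy]triisopropylsilane
Product: 10 (R)-2,2'-{4-[3,5-dimethoxy-4-(triisopropylsilyloxy)phenyl]butane-1,2-diyl}bis(4,4,5,5-tetramethyl-1,3,2-dioxaborolane)
Conditions: B2pin2 (1.05 equiv), Pt(dba)3 (1 mol %), (R,R)-3,5-diisopropylphenyl-TADDOL phenylphosphonite (1.2 mol %, see assumption), THF, 60 °C
Reagents that add atoms: bis(pinacolato)diboron, CC1(C)OB(OC1(C)C)B1OC(C)(C)C(C)(C)O1
Why: Pt-catalysed enantioselective alkene diboration (B–B oxidative addition, face-selective insertion of the alkene into Pt–B, reductive elimination) should add both borons syn, with the C5 configuration fixed by the chiral phosphonite.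

**Step 7**
Reactants: 5 3-[3-methoxy-4-(triisopropylsilyloxy)phenyl]propyl 2,4,6-triisopropylbenzoate; 10 (R)-1,2-bis(boronic ester)
Product: 14 (3R,5S)-1-[3-methoxy-4-(triisopropylsilyloxy)phenyl]-7-[3,5-dimethoxy-4-(triisopropylsilyloxy)phenyl]heptane-3,5-diol, via lithiated benzoate 11 (not isolated), via boronate complex 12 (not isolated), via 1,3-bis(boronate) 13 (not isolated)
Conditions: 5 (1.3 equiv), (−)-sparteine (1.3 equiv), s-BuLi (1.2 equiv), Et2O, −78 °C, 5 h; then 10 (1.0 equiv) in Et2O, −78 °C, 1 h, then 35 °C, 16 h; then NaBO3·4H2O, THF/H2O, rt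
Reagents that add atoms: sodium perborate tetrahydrate, [Na+].[O-]B1OO1.O.O.O.O
Why: s-BuLi/(−)-sparteine should remove the pro-S α-hydrogen of benzoate 5 (carbonyl-directed deprotonation) to give the configurationally stable (S)-lithio species 11, which adds with retention to the less hindered primary boron of 10 to give ate complex 12; on warming, the C4 methylene migrates from boron to C3 anti to the departing triisopropylbenzoate (stereospecific 1,2-metallate shift, inversion at C3), forming the C3–C4 bond and bis(boronate) 13, whose two C–B bonds are then oxidised with retention. The closest known reaction type is the lithiation–borylation (Matteson-type) homologation of boronic esters with sparteine-derived lithiated benzoates, in its site-selective form on 1,2-bis(boronic esters) for 1,3-diol synthesis. No ring is closed; the step joins the C1–C3 and C4–C7 fragments. C3 is set (R after oxidation) by the sparteine-controlled deprotonation and the retention/inversion sequence, while C5 (S after oxidation) is carried unchanged from step 6, so the syn relationship is a reagent-controlled pairing and the minor enantiomers of either partner should end up mainly in the separable anti diastereomer. The step needs site selectivity for the primary over the secondary Bpin group, which the bulk of the carbenoid and of the α-branched boronate should secure, and lithiation only at the O–CH2 group, which the benzoate carbonyl directs while the TIPS aryl ethers offer no competing acidic site.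

**Step 8**
Reactants: 14 (3R,5S)-diol
Product: 15 (3R,5S)-1-[3-methoxy-4-(triisopropylsilyloxy)phenyl]-7-[3,5-dimethoxy-4-(triisopropylsilyloxy)phenyl]heptane-3,5-diyl diacetate
Conditions: Ac2O (4 equiv), pyridine, DMAP (5 mol %), CH2Cl2, rt
Reagents that add atoms: acetic anhydride, CC(=O)OC(C)=O
Why: DMAP-catalysed acylation of both secondary alcohols should proceed without touching the stereocentres (O-acetylation).

**Step 9**
Reactants: 15 (3R,5S)-bis(TIPS) diacetate
Product: 16 (3R,5S)-1-(4-hydroxy-3-methoxyphenyl)-7-(4-hydroxy-3,5-dimethoxyphenyl)heptane-3,5-diyl diacetate (CNP0327377.1)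
Conditions: TBAF (2.4 equiv), AcOH (2.6 equiv), THF, 0 °C
Reagents that add atoms: none
Why: Fluoride-mediated cleavage of aryl silyl ethers is fast at 0 °C, and acetic acid buffering should keep the liberated phenoxides from attacking the secondary acetates (desilylation).

**Compound list**
1 | eugenol (4-allyl-2-methoxyphenol) | C=CCc1ccc(O)c(OC)c1 | starting material
2 | (4-allyl-2-methoxyphenoxy)triisopropylsilane | C=CCc1ccc(O[Si](C(C)C)(C(C)C)C(C)C)c(OC)c1 | intermediate
3 | 9-{3-[3-methoxy-4-(triisopropylsilyloxy)phenyl]propyl}-9-borabicyclo[3.3.1]nonane | COc1cc(CCCB2C3CCCC2CCC3)ccc1O[Si](C(C)C)(C(C)C)C(C)C | intermediate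
4 | 3-[3-methoxy-4-(triisopropylsilyloxy)phenyl]propan-1-ol | COc1cc(CCCO)ccc1O[Si](C(C)C)(C(C)C)C(C)C | intermediate
5 | 3-[3-methoxy-4-(triisopropylsilyloxy)phenyl]propyl 2,4,6-triisopropylbenzoate | COc1cc(CCCOC(=O)c2c(C(C)C)cc(C(C)C)cc2C(C)C)ccc1O[Si](C(C)C)(C(C)C)C(C)C | intermediate
6 | 4-bromo-2,6-dimethoxyphenol | COc1cc(Br)cc(OC)c1O | starting material
7 | (4-bromo-2,6-dimethoxyphenoxy)triisopropylsilane | COc1cc(Br)cc(OC)c1O[Si](C(C)C)(C(C)C)C(C)C | intermediate
8 | but-3-en-1-ylmagnesium bromide | C=CCC[Mg]Br | starting material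
9 | [4-(but-3-en-1-yl)-2,6-dimethoxyphenoxy]triisopropylsilane | C=CCCc1cc(OC)c(O[Si](C(C)C)(C(C)C)C(C)C)c(OC)c1 | intermediate
10 | (R)-2,2'-{4-[3,5-dimethoxy-4-(triisopropylsilyloxy)phenyl]butane-1,2-diyl}bis(4,4,5,5-tetramethyl-1,3,2-dioxaborolane) | COc1cc(CC[C@@H](CB2OC(C)(C)C(C)(C)O2)B2OC(C)(C)C(C)(C)O2)cc(OC)c1O[Si](C(C)C)(C(C)C)C(C)C | intermediate
11 | (S)-1-lithio-3-[3-methoxy-4-(triisopropylsilyloxy)phenyl]propyl 2,4,6-triisopropylbenzoate (as its sparteine complex) | COc1cc(CC[C@H]([Li])OC(=O)c2c(C(C)C)cc(C(C)C)cc2C(C)C)ccc1O[Si](C(C)C)(C(C)C)C(C)C | intermediate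
12 | lithium boronate complex: the primary boron of 10 bonded to the (S)-configured benzoate-bearing C3 of 11, C5 unchanged (R) | [Li+].COc1cc(CC[C@H]([B-]2(C[C@H](CCc3cc(OC)c(O[Si](C(C)C)(C(C)C)C(C)C)c(OC)c3)B3OC(C)(C)C(C)(C)O3)OC(C)(C)C(C)(C)O2)OC(=O)c2c(C(C)C)cc(C(C)C)cc2C(C)C)ccc1O[Si](C(C)C)(C(C)C)C(C)C | intermediate
13 | 2,2'-{(3R,5S)-1-[3-methoxy-4-(triisopropylsilyloxy)phenyl]-7-[3,5-dimethoxy-4-(triisopropylsilyloxy)phenyl]heptane-3,5-diyl}bis(4,4,5,5-tetramethyl-1,3,2-dioxaborolane) | COc1cc(CC[C@H](C[C@H](CCc2cc(OC)c(O[Si](C(C)C)(C(C)C)C(C)C)c(OC)c2)B2OC(C)(C)C(C)(C)O2)B2OC(C)(C)C(C)(C)O2)ccc1O[Si](C(C)C)(C(C)C)C(C)C | intermediate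
14 | (3R,5S)-1-[3-methoxy-4-(triisopropylsilyloxy)phenyl]-7-[3,5-dimethoxy-4-(triisopropylsilyloxy)phenyl]heptane-3,5-diol | COc1cc(CC[C@H](C[C@H](CCc2cc(OC)c(O[Si](C(C)C)(C(C)C)C(C)C)c(OC)c2)O)O)ccc1O[Si](C(C)C)(C(C)C)C(C)C | intermediate
15 | (3R,5S)-1-[3-methoxy-4-(triisopropylsilyloxy)phenyl]-7-[3,5-dimethoxy-4-(triisopropylsilyloxy)phenyl]heptane-3,5-diyl diacetate | COc1cc(CC[C@H](C[C@H](CCc2cc(OC)c(O[Si](C(C)C)(C(C)C)C(C)C)c(OC)c2)OC(C)=O)OC(C)=O)ccc1O[Si](C(C)C)(C(C)C)C(C)C | intermediate
16 | (3R,5S)-1-(4-hydroxy-3-methoxyphenyl)-7-(4-hydroxy-3,5-dimethoxyphenyl)heptane-3,5-diyl diacetate | COc1cc(CC[C@H](C[C@H](CCc2cc(OC)c(O)c(OC)c2)OC(C)=O)OC(C)=O)ccc1O | target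

**Step count.** Total: 9 steps. Longest linear sequence: 6 steps (1, 2, 3, 7, 8, 9 or 4, 5, 6, 7, 8, 9).

**Steps most likely to fail, with fallbacks**

Step 7. The lithiation may be incomplete or compete with ring metalation. The carbenoid may also attack the secondary boron or homologate twice, the hindered ate complex may rearrange slowly, and aryl silyl groups may be partly lost in the oxidative work-up. The fallback forms the same C3–C4 bond by dithiane-anion/epoxide coupling and sets C3 by 1,3-induction; it sets out from 9 and 4 and returns at 14. Alkene 9 is epoxidised (mCPBA, CH2Cl2) to racemic 2-{2-[3,5-dimethoxy-4-(triisopropylsilyloxy)phenyl]ethyl}oxirane F1. Hydrolytic kinetic resolution with the (salen)Co(III)–OAc enantiomer that leaves the (S)-epoxide (0.55 equiv H2O) should give (S)-2-{2-[3,5-dimethoxy-4-(triisopropylsilyloxy)phenyl]ethyl}oxirane F2. Alcohol 4 is oxidised (Dess–Martin periodinane) to 3-[3-methoxy-4-(triisopropylsilyloxy)phenyl]propanal F3 and converted (propane-1,3-dithiol, BF3·OEt2) into 2-{2-[3-methoxy-4-(triisopropylsilyloxy)phenyl]ethyl}-1,3-dithiane F4. Lithiation of F4 (n-BuLi, THF, −20 °C) and opening of F2 at its terminal carbon should give (S)-4-[3,5-dimethoxy-4-(triisopropylsilyloxy)phenyl]-1-(2-{2-[3-methoxy-4-(triisopropylsilyloxy)phenyl]ethyl}-1,3-dithian-2-yl)butan-2-ol F5. Dithiane removal (MeI, CaCO3, aq. MeCN) gives (S)-5-hydroxy-7-[3,5-dimethoxy-4-(triisopropylsilyloxy)phenyl]-1-[3-methoxy-4-(triisopropylsilyloxy)phenyl]heptan-3-one F6. Narasaka–Prasad reduction (Et2BOMe, NaBH4, THF/MeOH, −78 °C) of the boron chelate should then give syn-diol 14.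

Step 6. Facial selectivity may be poor, or of the wrong sense, on this electron-rich, silyl-substituted substrate, and the Pt catalyst may be inhibited. The fallback reaches the same bis(boronate) through a different C–B bond-forming logic; it sets out from 9 and returns at 10. Cross-metathesis of 9 with vinylboronic acid pinacol ester (second-generation Grubbs catalyst, CH2Cl2, 40 °C) should give (E)-2-{4-[3,5-dimethoxy-4-(triisopropylsilyloxy)phenyl]but-1-en-1-yl}-4,4,5,5-tetramethyl-1,3,2-dioxaborolane F7. Copper-catalysed enantioselective protoboration of F7 (CuCl, NaOt-Bu, chiral bisphosphine or NHC ligand, B2pin2, MeOH, THF) places copper on the boron-bearing carbon and the new boron on C5, and protonation should give 10.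

Step 9. Fluoride or the liberated phenoxides may cleave or transfer the secondary acetates. The fallback reverses the order of deprotection and acylation; it sets out from 14 and returns at 16. Desilylation of 14 (TBAF, THF) gives (3R,5S)-1-(4-hydroxy-3-methoxyphenyl)-7-(4-hydroxy-3,5-dimethoxyphenyl)heptane-3,5-diol F8. Peracetylation (Ac2O, pyridine, DMAP) gives the tetraacetate (3R,5S)-1-(4-acetoxy-3-methoxyphenyl)-7-(4-acetoxy-3,5-dimethoxyphenyl)heptane-3,5-diyl diacetate F9. Chemoselective aminolysis of the two aryl acetates (pyrrolidine, CH2Cl2, 0 °C) should leave the alkyl acetates and give 16. This sequence would also absorb any early loss of silyl groups in step 7.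

**Further compounds**
F1 | step 7 | rac-2-{2-[3,5-dimethoxy-4-(triisopropylsilyloxy)phenyl]ethyl}oxirane | COc1cc(CCC2CO2)cc(OC)c1O[Si](C(C)C)(C(C)C)C(C)C
F2 | step 7 | (S)-2-{2-[3,5-dimethoxy-4-(triisopropylsilyloxy)phenyl]ethyl}oxirane | COc1cc(CC[C@H]2CO2)cc(OC)c1O[Si](C(C)C)(C(C)C)C(C)C
F3 | step 7 | 3-[3-methoxy-4-(triisopropylsilyloxy)phenyl]propanal | COc1cc(CCC=O)ccc1O[Si](C(C)C)(C(C)C)C(C)C
F4 | step 7 | 2-{2-[3-methoxy-4-(triisopropylsilyloxy)phenyl]ethyl}-1,3-dithiane | COc1cc(CCC2SCCCS2)ccc1O[Si](C(C)C)(C(C)C)C(C)C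
F5 | step 7 | (S)-4-[3,5-dimethoxy-4-(triisopropylsilyloxy)phenyl]-1-(2-{2-[3-methoxy-4-(triisopropylsilyloxy)phenyl]ethyl}-1,3-dithian-2-yl)butan-2-ol | COc1cc(CCC2(C[C@@H](O)CCc3cc(OC)c(O[Si](C(C)C)(C(C)C)C(C)C)c(OC)c3)SCCCS2)ccc1O[Si](C(C)C)(C(C)C)C(C)C
F6 | step 7 | (S)-5-hydroxy-7-[3,5-dimethoxy-4-(triisopropylsilyloxy)phenyl]-1-[3-methoxy-4-(triisopropylsilyloxy)phenyl]heptan-3-one | COc1cc(CCC(=O)C[C@@H](O)CCc2cc(OC)c(O[Si](C(C)C)(C(C)C)C(C)C)c(OC)c2)ccc1O[Si](C(C)C)(C(C)C)C(C)C
F7 | step 6 | (E)-2-{4-[3,5-dimethoxy-4-(triisopropylsilyloxy)phenyl]but-1-en-1-yl}-4,4,5,5-tetramethyl-1,3,2-dioxaborolane | COc1cc(CC/C=C/B2OC(C)(C)C(C)(C)O2)cc(OC)c1O[Si](C(C)C)(C(C)C)C(C)C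
F8 | step 9 | (3R,5S)-1-(4-hydroxy-3-methoxyphenyl)-7-(4-hydroxy-3,5-dimethoxyphenyl)heptane-3,5-diol | COc1cc(CC[C@H](C[C@H](CCc2cc(OC)c(O)c(OC)c2)O)O)ccc1O
F9 | step 9 | (3R,5S)-1-(4-acetoxy-3-methoxyphenyl)-7-(4-acetoxy-3,5-dimethoxyphenyl)heptane-3,5-diyl diacetate | COc1cc(CC[C@H](C[C@H](CCc2cc(OC)c(OC(C)=O)c(OC)c2)OC(C)=O)OC(C)=O)ccc1OC(C)=O
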